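**Retrosynthetic overview**

1. Feature: in the cyclohexane C5–C6–C7–C8–C9–C10, C6 carries an oxygen and the neighbouring C5 carries the 2-propenyl unit C4(=C3H2)–C15. This is a homoallylic alcohol of the isopulegol type, the retron of an intramolecular carbonyl-ene reaction.
2. Key disconnection C5–C6: ene closure of trans-lactone aldehyde 17 (C6 aldehyde on C7; C10 bearing CH3, the C1=C2 vinyl group and the 2-methylpropenyl group C5=C4Me2) gives 18.
3. C9–C10: allylboration of lactone aldehyde 7 with the (2Z)-dienylboronate 14 sets C9 and quaternary C10. C6–C7: conjugate addition of 2-lithio-1,3-dithiane to the (R)-butenolide, anti to C8, sets C7.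
4. After ring closure: C6 is inverted by oxidation/L-Selectride, C13 is added by Mannich methylenation, O6 is angeloylated, C15 is oxidised (SeO2, then MnO2) and O9 is desilylated.
5. Ring order: the γ-lactone (C7, C8, C11, C12, O) comes intact from butenolide 1; the cyclohexane is the only ring formed (step 12).

Key step: step 12

Assumption: the R enantiomer of 5-(hydroxymethyl)furan-2(5H)-one (1) is taken as a catalogue compound, as its S enantiomer is.

Atom labels C1–C15 follow the elemane numbering used in the overview.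

**Route**

Step 1
Reactants: 1 (5R)-5-(hydroxymethyl)furan-2(5H)-one
Product: 2 (5R)-5-(TBS-oxymethyl)furan-2(5H)-one
Conditions: TBSCl, imidazole, DMF, 0 °C → rt
Reagents that add atoms: tert-butyldimethylsilyl chloride, CC(C)(C)[Si](C)(C)Cl
Why: Imidazole-promoted silylation of the primary alcohol (Corey TBS protection) masks the hydroxyl before the carbanion addition and enlarges the C8 side chain that will direct the next step; C8 is untouched.

Step 2
Reactants: 2 (5R)-5-(TBS-oxymethyl)furan-2(5H)-one; 3 1,3-dithiane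
Product: 5 trans-4-(1,3-dithian-2-yl)-5-(TBS-oxymethyl) lactone (4R,5R), via 2-lithio-1,3-dithiane 4 (not isolated)
Conditions: 3, n-BuLi, THF, −30 °C; HMPA, −78 °C; then 2; AcOH
Reagents that add atoms: none
Why: Corey–Seebach 2-lithio-1,3-dithiane, made solvent-separated by HMPA, adds to the butenolide in the 1,4 (Michael) sense and approaches C7 anti to the C8 silyloxymethyl group, which sets the trans C7/C8 relationship by 1,2-induction and makes the dithiane carbon the future C6.

Step 3
Reactants: 5 trans-dithianyl lactone silyl ether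
Product: 6 (4R,5R)-4-(1,3-dithian-2-yl)-5-(hydroxymethyl)oxolan-2-one
Conditions: HF·pyridine, THF–pyridine, 0 °C → rt
Reagents that add atoms: none
Why: Fluoride cleavage of a primary TBS ether under acidic, non-basic conditions leaves the lactone, the thioacetal and the C7/C8 centres unchanged.

Step 4
Reactants: 6 hydroxymethyl lactone
Product: 7 (2R,3R)-3-(1,3-dithian-2-yl)-5-oxooxolane-2-carbaldehyde
Conditions: (COCl)2, DMSO, CH2Cl2, −78 °C; Et3N, −78 → −20 °C
Reagents that add atoms: none
Why: Swern oxidation at low temperature gives the C9 aldehyde without touching the thioacetal, and cold work-up keeps the α-oxygenated C8 centre from epimerising; the aldehyde is used crude.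

Step 5
Reactants: 8 but-2-yn-1-ol
Product: 10 (2Z)-3-iodobut-2-en-1-ol, via cyclic alkenylalanate 9 (not isolated)
Conditions: Red-Al, THF, 0 °C → rt; EtOAc; then I2, THF, −78 → 0 °C
Reagents that add atoms: iodine, II
Why: Alkoxide-directed trans-hydroalumination of the propargylic alcohol places aluminium on C3 cis to the CH2O group in a five-membered alanate, and iodinolysis with retention gives the Z vinyl iodide.

Step 6
Reactants: 10 (2Z)-3-iodobut-2-en-1-ol; 11 2-methylprop-1-enylboronic acid pinacol ester
Product: 12 (2Z)-3,5-dimethylhexa-2,4-dien-1-ol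
Conditions: Pd(dppf)Cl2 (5 mol %), K3PO4 (aq), THF, 50 °C
Reagents that add atoms: none
Why: Suzuki–Miyaura coupling of an alkenyl iodide with an alkenylboronate proceeds with retention at both sp2 carbons, so the 2-methylpropenyl group ends cis to CH2OH (2Z).

Step 7
Reactants: 12 (2Z)-dienol
Product: 13 (2Z)-3,5-dimethylhexa-2,4-dien-1-yl acetate
Conditions: Ac2O, Et3N, DMAP (cat.), CH2Cl2, 0 °C
Reagents that add atoms: acetic anhydride, CC(=O)OC(C)=O
Why: DMAP-catalysed acetylation provides the leaving group for nickel under non-ionising conditions that should not isomerise the diene.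

Step 8
Reactants: 13 (2Z)-dienyl acetate
Product: 14 (2Z)-3,5-dimethylhexa-2,4-dien-1-ylboronic acid pinacol ester
Conditions: B2pin2, Ni(cod)2 (5 mol %), PCy3 (10 mol %), EtOAc, rt
Reagents that add atoms: bis(pinacolato)diboron, CC1(C)OB(OC1(C)C)B1OC(C)(C)C(C)(C)O1
Why: Nickel(0)-catalysed Miyaura-type borylation of an allylic acetate delivers boron to the unsubstituted allyl terminus, and because the 3,3-disubstituted terminus of the π-allyl intermediate does not readily pass through a σ-bound form, the Z geometry should be retained.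

Step 9
Reactants: 7 lactone aldehyde; 14 (2Z)-dienylboronate
Product: 15 (4R,5R)-4-(1,3-dithian-2-yl)-5-[(1S,2S)-2-ethenyl-1-hydroxy-2,4-dimethylpent-3-en-1-yl]oxolan-2-one
Conditions: toluene, 4 Å MS, rt → 40 °C; aq. NaHCO3 work-up
Reagents that add atoms: none
Why: Thermal allylboration through a Zimmerman–Traxler chair bonds the γ-carbon to the aldehyde, which creates quaternary C10 with the E-disposed methyl anti and the Z-disposed 2-methylpropenyl syn to the new C9 oxygen (hence the Z reagent, used as a configurationally stable boronate), while Felkin–Anh (Cornforth) attack anti to the C8–O bond, reinforced by the Z γ-substituent, gives the 8,9-anti C9 alcohol.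

Step 10
Reactants: 15 homoallylic alcohol
Product: 16 C9 TBS ether (4R,5R,1'S,2'S)
Conditions: TBSOTf, 2,6-lutidine, CH2Cl2, −78 → 0 °C
Reagents that add atoms: tert-butyldimethylsilyl trifluoromethanesulfonate, CC(C)(C)[Si](C)(C)OS(=O)(=O)C(F)(F)F
Why: The silyl triflate with 2,6-lutidine silylates the hindered neopentyl-type secondary alcohol, and the buffered conditions leave the skipped diene and the thioacetal intact.

Step 11
Reactants: 16 dithianyl lactone TBS ether
Product: 17 (2R,3R)-2-[(1S,2S)-1-(TBS-oxy)-2-ethenyl-2,4-dimethylpent-3-en-1-yl]-5-oxooxolane-3-carbaldehyde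
Conditions: MeI, CaCO3, MeCN–H2O (9:1), 40 °C
Reagents that add atoms: water, O
Why: S-Methylation of the dithiane and hydrolysis of the sulfonium (alkylative thioacetal cleavage) releases the C6 aldehyde under near-neutral conditions that spare the alkenes and the silyl ether; the trans C7 configuration is also the thermodynamically preferred one.

Step 12
Reactants: 17 trans-lactone aldehyde
Product: 18 cyclised alcohol (3aS,4R,5S,6S,7S,7aR): 6α-OH equatorial, 5β-(prop-1-en-2-yl), 9α-OTBS
Conditions: Me2AlCl (2.2 equiv), CH2Cl2, −78 → −20 °C; aq. Rochelle salt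
Reagents that add atoms: none
Why: Me2AlCl binds the C6 aldehyde (a second equivalent is held by the lactone carbonyl) and the nucleophilic C5 of the trisubstituted alkene attacks the activated carbonyl while a hydrogen of the C4 methyl trans to C10 passes to oxygen, a concerted but asynchronous intramolecular carbonyl-ene reaction of the citronellal-to-isopulegol kind (Oppolzer type I), after which the aluminium alkoxide loses methane and so removes the proton source. The cyclohexane C5–C10 closes by 6-exo attack on the carbonyl with the ene double bond left exocyclic as C4=C3, through a chair in which the lactone bonds at C7 and C8 are both equatorial, which fixes the C9 silyloxy and the C10 methyl as axial and the vinyl as equatorial. C5 is set by the C5=C4 unit taking the equatorial position, since an axial one would meet the axial C9–OTBS and C7–H on the α-face, which gives the β-propenyl group and α-H of the target. C6 is set by the complexed carbonyl oxygen lying equatorial (α), gauche to C4 as the hydrogen transfer requires, because the axial alternative would be syn-diaxial to the C10 methyl; this is the C6 epimer of the target and is inverted in steps 13 and 14. The step needs the 2-methylpropenyl group to react and not the vinyl group, which is secured because only the former can place positive charge on a tertiary carbon (C4) and offer an allylic hydrogen, and it needs ene closure to outrun methyl transfer from aluminium, which low temperature and the six-membered intramolecular closure favour.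

Step 13
Reactants: 18 6α-alcohol
Product: 19 C6 ketone (3aR,5S,6S,7S,7aR)
Conditions: Dess–Martin periodinane, NaHCO3, CH2Cl2, 0 °C → rt
Reagents that add atoms: none
Why: Dess–Martin oxidation under buffered, non-basic conditions gives the β,γ-unsaturated ketone without moving the C4=C3 double bond into conjugation or epimerising C5 and C7; the ketone is used directly.

Step 14
Reactants: 19 C6 ketone
Product: 20 6β-alcohol (3aS,4S,5S,6S,7S,7aR)
Conditions: L-Selectride, THF, −78 °C; AcOH
Reagents that add atoms: none
Why: L-Selectride delivers hydride along the equatorial trajectory from the α-face, because axial approach on the β-face is blocked by the syn-axial C10 methyl, which gives the axial 6β-alcohol of the target and leaves the lactone untouched at −78 °C.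

Step 15
Reactants: 20 6β-alcohol; 21 N,N-dimethylmethyleneiminium iodide (Eschenmoser's salt)
Product: 22 C11 dimethylaminomethyl lactone (Mannich base, C11 epimers)
Conditions: LDA (2.3 equiv), THF, −78 → −40 °C; then 21, −78 → 0 °C
Reagents that add atoms: none
Why: Double deprotonation (C6 alkoxide, then lactone enolate) and Mannich reaction of the C11 enolate with Eschenmoser's salt introduces C13; the new C11 centre is removed in the next step, so its configuration is immaterial, and direct acyl transfer to the C6 alkoxide is not expected because O6 (axial, β) and O8 (equatorial, α) cannot both reach C12.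

Step 16
Reactants: 22 Mannich base
Product: 24 α-methylene lactone 6β-alcohol (3aS,4S,5S,6S,7S,7aR), via trimethylammonium iodide 23 (not isolated)
Conditions: MeI, MeOH, rt; then aq. NaHCO3, EtOAc, rt
Reagents that add atoms: none
Why: N-Methylation followed by bicarbonate-induced β-elimination (Hofmann-type elimination of the quaternised Mannich base) gives the C11=C13 methylene lactone; oxa-Michael closure of the C6 hydroxyl onto C13 would be 5-endo-trig and is not expected.

Step 17
Reactants: 24 α-methylene lactone 6β-alcohol; 25 angelic acid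
Product: 27 6β-angelate (3aS,4S,5S,6S,7S,7aR), via angelic 2,4,6-trichlorobenzoic anhydride 26 (not isolated)
Conditions: 25, 2,4,6-trichlorobenzoyl chloride, Et3N, toluene, rt; then 24, 80 °C
Reagents that add atoms: none
Why: Yamaguchi-type esterification through the mixed anhydride, run without DMAP, acylates the C6 hydroxyl at the less shielded angeloyl carbonyl and is the usual way to keep the Z (angelate) geometry from isomerising to the tiglate.

Step 18
Reactants: 27 6β-angelate
Product: 28 C15 allylic alcohol (3aS,4S,5S,6S,7S,7aR)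
Conditions: SeO2 (0.5 equiv), t-BuOOH, CH2Cl2, 0 °C → rt
Reagents that add atoms: selenium dioxide, O=[Se]=O (oxygen atom; reoxidised by t-BuOOH)
Why: Selenium dioxide allylic oxidation (ene reaction, then [2,3]-shift; catalytic Sharpless variant) attacks the most electron-rich alkene, the 1,1-disubstituted C4=C3, and hydroxylates its methyl (C15) in preference to the hindered C5 methine, while the vinyl group has no allylic hydrogen and the two conjugated alkenes are deactivated.

Step 19
Reactants: 28 C15 allylic alcohol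
Product: 29 C15 enal, O9-TBS (3aS,4S,5R,6S,7S,7aR)
Conditions: MnO2, CH2Cl2, rt
Reagents that add atoms: none
Why: Activated MnO2 oxidises only the allylic primary alcohol to the enal and also converges any enal already formed in step 18.

Step 20
Reactants: 29 silylated enal
Product: 30 CNP0277836.2 (target)
Conditions: HF·pyridine, THF, 0 °C → rt
Reagents that add atoms: none
Why: HF·pyridine removes the hindered secondary TBS ether under mildly acidic conditions that tolerate the enal, the α-methylene lactone and the angelate, giving the target with C8 from 1 and C7, C9/C10, C5 and C6 as set in steps 2, 9, 12 and 14.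

**Compound list**

1 | (5R)-5-(hydroxymethyl)furan-2(5H)-one | OC[C@@H]1OC(=O)C=C1 | starting material
2 | (5R)-5-{[tert-butyl(dimethyl)silyl]oxymethyl}furan-2(5H)-one | CC(C)(C)[Si](C)(C)OC[C@@H]1OC(=O)C=C1 | intermediate
3 | 1,3-dithiane | C1CSCSC1 | starting material
4 | 2-lithio-1,3-dithiane | [Li]C1SCCCS1 | intermediate (not isolated)
5 | (4R,5R)-5-{[tert-butyl(dimethyl)silyl]oxymethyl}-4-(1,3-dithian-2-yl)oxolan-2-one | C1CSC(SC1)[C@@H]1CC(=O)O[C@H]1CO[Si](C)(C)C(C)(C)C | intermediate
6 | (4R,5R)-4-(1,3-dithian-2-yl)-5-(hydroxymethyl)oxolan-2-one | C1CSC(SC1)[C@@H]1CC(=O)O[C@H]1CO | intermediate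
7 | (2R,3R)-3-(1,3-dithian-2-yl)-5-oxooxolane-2-carbaldehyde | C1CSC(SC1)[C@@H]1CC(=O)O[C@H]1C=O | intermediate
8 | but-2-yn-1-ol | CC#CCO | starting material
9 | sodium 2,2-bis(2-methoxyethoxy)-3-methyl-2,5-dihydro-1,2-oxaaluminol-2-uide (cyclic alkenylalanate) | CC1=CCO[Al-]1(OCCOC)OCCOC.[Na+] | intermediate (not isolated)
10 | (2Z)-3-iodobut-2-en-1-ol | C/C(I)=C/CO | intermediate
11 | 4,4,5,5-tetramethyl-2-(2-methylprop-1-en-1-yl)-1,3,2-dioxaborolane | CC(C)=CB1OC(C)(C)C(C)(C)O1 | starting material
12 | (2Z)-3,5-dimethylhexa-2,4-dien-1-ol | C/C(C=C(C)C)=C/CO | intermediate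
13 | (2Z)-3,5-dimethylhexa-2,4-dien-1-yl acetate | C/C(C=C(C)C)=C/COC(C)=O | intermediate
14 | 2-[(2Z)-3,5-dimethylhexa-2,4-dien-1-yl]-4,4,5,5-tetramethyl-1,3,2-dioxaborolane | C/C(C=C(C)C)=C/CB1OC(C)(C)C(C)(C)O1 | intermediate
15 | (4R,5R)-4-(1,3-dithian-2-yl)-5-[(1S,2S)-2-ethenyl-1-hydroxy-2,4-dimethylpent-3-en-1-yl]oxolan-2-one | C1CSC(SC1)[C@@H]1CC(=O)O[C@H]1[C@@H](O)[C@@](C)(C=C)C=C(C)C | intermediate
16 | (4R,5R)-5-[(1S,2S)-1-{[tert-butyl(dimethyl)silyl]oxy}-2-ethenyl-2,4-dimethylpent-3-en-1-yl]-4-(1,3-dithian-2-yl)oxolan-2-one | C1CSC(SC1)[C@@H]1CC(=O)O[C@H]1[C@@H](O[Si](C)(C)C(C)(C)C)[C@@](C)(C=C)C=C(C)C | intermediate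
17 | (2R,3R)-2-[(1S,2S)-1-{[tert-butyl(dimethyl)silyl]oxy}-2-ethenyl-2,4-dimethylpent-3-en-1-yl]-5-oxooxolane-3-carbaldehyde | O=C[C@@H]1CC(=O)O[C@H]1[C@@H](O[Si](C)(C)C(C)(C)C)[C@@](C)(C=C)C=C(C)C | intermediate
18 | (3aS,4R,5S,6S,7S,7aR)-7-{[tert-butyl(dimethyl)silyl]oxy}-6-ethenyl-4-hydroxy-6-methyl-5-(prop-1-en-2-yl)hexahydro-1-benzofuran-2(3H)-one | C=C[C@]1(C)[C@H](O[Si](C)(C)C(C)(C)C)[C@@H]2OC(=O)C[C@H]2[C@H](O)[C@H]1C(=C)C | intermediate
19 | (3aR,5S,6S,7S,7aR)-7-{[tert-butyl(dimethyl)silyl]oxy}-6-ethenyl-6-methyl-5-(prop-1-en-2-yl)hexahydro-1-benzofuran-2,4-dione | C=C[C@]1(C)[C@H](O[Si](C)(C)C(C)(C)C)[C@@H]2OC(=O)C[C@H]2C(=O)[C@H]1C(=C)C | intermediate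
20 | (3aS,4S,5S,6S,7S,7aR)-7-{[tert-butyl(dimethyl)silyl]oxy}-6-ethenyl-4-hydroxy-6-methyl-5-(prop-1-en-2-yl)hexahydro-1-benzofuran-2(3H)-one | C=C[C@]1(C)[C@H](O[Si](C)(C)C(C)(C)C)[C@@H]2OC(=O)C[C@H]2[C@@H](O)[C@H]1C(=C)C | intermediate
21 | N,N-dimethylmethyleneiminium iodide (Eschenmoser's salt) | C=[N+](C)C.[I-] | starting material
22 | (3aS,4S,5S,6S,7S,7aR)-7-{[tert-butyl(dimethyl)silyl]oxy}-3-[(dimethylamino)methyl]-6-ethenyl-4-hydroxy-6-methyl-5-(prop-1-en-2-yl)hexahydro-1-benzofuran-2(3H)-one (C3 epimers, configuration immaterial) | C=C[C@]1(C)[C@H](O[Si](C)(C)C(C)(C)C)[C@@H]2OC(=O)C(CN(C)C)[C@H]2[C@@H](O)[C@H]1C(=C)C | intermediate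
23 | N,N,N-trimethylammonium iodide of 22 | C=C[C@]1(C)[C@H](O[Si](C)(C)C(C)(C)C)[C@@H]2OC(=O)C(C[N+](C)(C)C)[C@H]2[C@@H](O)[C@H]1C(=C)C.[I-] | intermediate (not isolated)
24 | (3aS,4S,5S,6S,7S,7aR)-7-{[tert-butyl(dimethyl)silyl]oxy}-6-ethenyl-4-hydroxy-6-methyl-3-methylidene-5-(prop-1-en-2-yl)hexahydro-1-benzofuran-2(3H)-one | C=C[C@]1(C)[C@H](O[Si](C)(C)C(C)(C)C)[C@@H]2OC(=O)C(=C)[C@H]2[C@@H](O)[C@H]1C(=C)C | intermediate
25 | (2Z)-2-methylbut-2-enoic acid (angelic acid) | C/C=C(/C)C(=O)O | starting material
26 | (2Z)-2-methylbut-2-enoic 2,4,6-trichlorobenzoic anhydride | C/C=C(/C)C(=O)OC(=O)c1c(Cl)cc(Cl)cc1Cl | intermediate (not isolated)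
27 | (3aS,4S,5S,6S,7S,7aR)-7-{[tert-butyl(dimethyl)silyl]oxy}-6-ethenyl-6-methyl-3-methylidene-2-oxo-5-(prop-1-en-2-yl)octahydro-1-benzofuran-4-yl (2Z)-2-methylbut-2-enoate | C=C[C@]1(C)[C@H](O[Si](C)(C)C(C)(C)C)[C@@H]2OC(=O)C(=C)[C@H]2[C@@H](OC(=O)/C(C)=C\C)[C@H]1C(=C)C | intermediate
28 | (3aS,4S,5S,6S,7S,7aR)-7-{[tert-butyl(dimethyl)silyl]oxy}-6-ethenyl-5-(3-hydroxyprop-1-en-2-yl)-6-methyl-3-methylidene-2-oxooctahydro-1-benzofuran-4-yl (2Z)-2-methylbut-2-enoate | C=C[C@]1(C)[C@H](O[Si](C)(C)C(C)(C)C)[C@@H]2OC(=O)C(=C)[C@H]2[C@@H](OC(=O)/C(C)=C\C)[C@H]1C(=C)CO | intermediate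
29 | (3aS,4S,5R,6S,7S,7aR)-7-{[tert-butyl(dimethyl)silyl]oxy}-6-ethenyl-6-methyl-3-methylidene-2-oxo-5-(3-oxoprop-1-en-2-yl)octahydro-1-benzofuran-4-yl (2Z)-2-methylbut-2-enoate | C=C[C@]1(C)[C@H](O[Si](C)(C)C(C)(C)C)[C@@H]2OC(=O)C(=C)[C@H]2[C@@H](OC(=O)/C(C)=C\C)[C@H]1C(=C)C=O | intermediate
30 | CNP0277836.2: (3aS,4S,5R,6S,7S,7aR)-6-ethenyl-7-hydroxy-6-methyl-3-methylidene-2-oxo-5-(3-oxoprop-1-en-2-yl)octahydro-1-benzofuran-4-yl (2Z)-2-methylbut-2-enoate | C=C[C@]1(C)[C@H](O)[C@@H]2OC(=O)C(=C)[C@H]2[C@@H](OC(=O)/C(C)=C\C)[C@H]1C(=C)C=O | target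

**Step count and risks**

Total step count: 20. Longest linear sequence: 16 steps (steps 1–4 and 9–20 from 1; equally steps 5–8 and 9–20 from 8).

Steps most likely to fail:

Step 12 (ene closure). The required chair builds a cyclohexane trans-fused to the lactone, so closure may be slow enough for methyl transfer from aluminium to the aldehyde, chloride capture at C4, or closure through a boat (axial C6 oxygen or C5 epimer) to compete. The fallback makes the same C5–C6 bond by a metal-mediated allylation in place of the pericyclic step. It sets out from 17: catalytic SeO2/t-BuOOH hydroxylates the (E)-methyl of the 2-methylpropenyl group to give the (E)-allylic alcohol aldehyde F1. Mesylation (MsCl, Et3N, −20 °C) and displacement with LiBr give the allylic bromide aldehyde F2. CrCl2 in THF (intramolecular Nozaki–Hiyama allylation) then closes the ring through the γ-carbon C5 in a chair with anti selectivity, leaving the bromide-bearing carbon as C3H2 and the other methyl as C15, and comes back to the route at 18.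

Step 8 (allylic borylation). Syn/anti exchange in the allylnickel intermediate, or boron delivery to the far end of the pentadienyl system, would erode the Z geometry, and step 9 would translate this into the C10 epimer. The fallback uses a silicon reagent made without a π-allyl metal intermediate. It sets out from 12: MsCl, LiCl and collidine in DMF at 0 °C give the (2Z)-allylic chloride F3 with retention. HSiCl3, CuCl (cat.) and i-Pr2NEt in Et2O give the (2Z)-allyltrichlorosilane F4 by direct substitution. Addition of aldehyde 7 in DMF at 0 °C (Lewis-base-activated allylation through a closed chair, same stereochemical course as the boronate) comes back to the route at 15 and bypasses 13 and 14.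

Step 17 (angeloylation). Acylation of the axial C6 hydroxyl, screened by the syn-axial C10 methyl and by both ring neighbours, may be so slow that Z→E isomerisation of the acyl donor or amine addition to the methylene lactone takes over. The fallback builds the angelate double bond on the ester after acylation with a small acyl donor. It sets out from 24: DCC/DMAP coupling with 2-[bis(2,2,2-trifluoroethoxy)phosphoryl]propanoic acid (acylation through the phosphonoketene, which is little sensitive to hindrance) gives the phosphonate ester F5. KHMDS/18-crown-6 and acetaldehyde in THF at −78 °C (Z-selective Still–Gennari olefination) then come back to the route at 27.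

**Further compounds**

F1 | step 12 | (2R,3R)-2-[(1S,2S,3E)-1-{[tert-butyl(dimethyl)silyl]oxy}-2-ethenyl-5-hydroxy-2,4-dimethylpent-3-en-1-yl]-5-oxooxolane-3-carbaldehyde | O=C[C@@H]1CC(=O)O[C@H]1[C@@H](O[Si](C)(C)C(C)(C)C)[C@@](C)(C=C)/C=C(\C)CO
F2 | step 12 | (2R,3R)-2-[(1S,2S,3E)-5-bromo-1-{[tert-butyl(dimethyl)silyl]oxy}-2-ethenyl-2,4-dimethylpent-3-en-1-yl]-5-oxooxolane-3-carbaldehyde | O=C[C@@H]1CC(=O)O[C@H]1[C@@H](O[Si](C)(C)C(C)(C)C)[C@@](C)(C=C)/C=C(\C)CBr
F3 | step 8 | (2Z)-1-chloro-3,5-dimethylhexa-2,4-diene | C/C(C=C(C)C)=C/CCl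
F4 | step 8 | trichloro[(2Z)-3,5-dimethylhexa-2,4-dien-1-yl]silane | C/C(C=C(C)C)=C/C[Si](Cl)(Cl)Cl
F5 | step 17 | (3aS,4S,5S,6S,7S,7aR)-7-{[tert-butyl(dimethyl)silyl]oxy}-6-ethenyl-6-methyl-3-methylidene-2-oxo-5-(prop-1-en-2-yl)octahydro-1-benzofuran-4-yl 2-[bis(2,2,2-trifluoroethoxy)phosphoryl]propanoate | C=C[C@]1(C)[C@H](O[Si](C)(C)C(C)(C)C)[C@@H]2OC(=O)C(=C)[C@H]2[C@@H](OC(=O)C(C)P(=O)(OCC(F)(F)F)OCC(F)(F)F)[C@H]1C(=C)C
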